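## Retrosynthetic overview

1. The target is opened at C6–C7 and at the lactone C–O bond: the last step is an intramolecular CrCl2 Barbier allylation–lactonisation of a fully esterified, epoxidised seco enal/allylic bromide. It closes the ten-membered carbocycle and the α-methylene-γ-lactone together and sets C6 and C7.
2. The seco chain comes from cross-metathesis (C7=C11, with a 2-(bromomethyl)acrylate), Shi epoxidation (C1–C10 oxirane) and two esterifications (C3, C8).
3. The carbon chain comes from an asymmetric Nozaki–Hiyama–Kishi union (C3–C4) of a Z-iodobutenol ether with a β,γ-unsaturated aldehyde. That aldehyde is made by Negishi carboalumination/ethylene oxide opening of an enyne derived from (S)-vinyloxirane (source of C8).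
4. The C8 acid side chain comes from Sharpless epoxidation and oxidation of tiglyl alcohol.
5. Ring order: side-chain oxirane (step 1), ring oxirane (step 14), then carbocycle and lactone in one operation (step 18).

Assumptions: germacranolide locants are used for chain carbons (lactone C12(=O)–O–C6, exocyclic CH2 = C13); the C8 acyl group is the cis-dimethyl (tiglate-derived) (2R,3S)-oxirane encoded in the SMILES; in step 10 the ligand antipode is the one that gives the 4S alcohol.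

## Route

Step 1
Reactants: 1 (E)-2-methylbut-2-en-1-ol
Product: 2 [(2S,3S)-2,3-dimethyloxiran-2-yl]methanol
Conditions: Ti(OiPr)4 (10 mol%), L-(+)-diethyl tartrate (12 mol%), t-BuOOH, 4 Å sieves, CH2Cl2, −20 °C
Reagents that add atoms: tert-butyl hydroperoxide, CC(C)(C)OO
Why: Sharpless asymmetric epoxidation, in which the L-(+)-tartrate titanium complex delivers oxygen to the face that gives the 2S,3S epoxy alcohol (same sense as geraniol to its 2S,3S epoxide) and the E alkene fixes the cis relation of the two methyl groups.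

Step 2
Reactants: 2 [(2S,3S)-2,3-dimethyloxiran-2-yl]methanol
Product: 3 (2R,3S)-2,3-dimethyloxirane-2-carboxylic acid
Conditions: RuCl3 (2 mol%), NaIO4 (4 equiv), MeCN/CCl4/H2O, 0 °C → rt
Reagents that add atoms: sodium periodate, [Na+].[O-]I(=O)(=O)=O
Why: Ruthenium tetroxide-catalysed (RuCl3/NaIO4) oxidation of the primary alcohol to the acid leaves the oxirane and both stereocentres untouched (the C2 descriptor changes from S to R only because CO2H outranks the ring carbon).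

Step 3
Reactants: 4 but-2-yn-1-ol
Product: 6 (2Z)-3-iodobut-2-en-1-ol, via cyclic vinylalanate 5 (not isolated)
Conditions: NaAlH2(OCH2CH2OMe)2 (1.5 equiv), THF, 0 °C → rt; then I2, −78 → 0 °C
Reagents that add atoms: iodine, II
Why: Hydroxyl-directed trans-hydroalumination of the propargylic alcohol puts aluminium on C3 anti to the new C2–H, and iodinolysis with retention gives only the Z vinyl iodide (I cis to CH2OH).

Step 4
Reactants: 6 (2Z)-3-iodobut-2-en-1-ol
Product: 7 1-({[(2Z)-3-iodobut-2-en-1-yl]oxy}methyl)-4-methoxybenzene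
Conditions: NaH, 4-methoxybenzyl chloride, Bu4NI (cat.), THF/DMF, 0 °C → rt
Reagents that add atoms: 4-methoxybenzyl chloride, COc1ccc(CCl)cc1
Why: Williamson etherification of the primary alkoxide masks the future C6 oxygen as a PMB ether that is removable oxidatively at the end; the vinyl iodide is inert to NaH.

Step 5
Reactants: 8 rac-2-vinyloxirane
Product: 9 (2S)-2-vinyloxirane
Conditions: (S,S)-Co(salen)(OAc) (0.5 mol%; salen = N,N′-bis(3,5-di-tert-butylsalicylidene)cyclohexane-1,2-diamine dianion; trivalent cobalt), H2O (0.55 equiv), 0 °C → rt; distil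
Reagents that add atoms: none
Why: Jacobsen hydrolytic kinetic resolution, in which the (S,S) catalyst hydrolyses the R epoxide to its diol and leaves the volatile S epoxide in high ee.

Step 6
Reactants: 9 (2S)-2-vinyloxirane
Product: 10 (3R)-hex-1-en-5-yn-3-ol
Conditions: LiC≡CH·H2NCH2CH2NH2 (1.5 equiv), DMSO, 0 °C → rt; then H2O
Reagents that add atoms: lithium acetylide (ethylenediamine complex), [Li+].[C-]#C
Why: SN2 opening of the epoxide at its unsubstituted carbon by the hard acetylide in DMSO (no Lewis acid, so no allylic or SN2′ attack) leaves the stereocentre untouched; it becomes C8 (R).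

Step 7
Reactants: 10 (3R)-hex-1-en-5-yn-3-ol
Product: 11 tert-butyl{[(3R)-hex-1-en-5-yn-3-yl]oxy}dimethylsilane
Conditions: TBSCl, imidazole, DMF, rt
Reagents that add atoms: tert-butyldimethylsilyl chloride, CC(C)(C)[Si](C)(C)Cl
Why: Imidazole-assisted silylation protects the C8 hydroxyl so that it survives AlMe3 and can later be distinguished from the C3 hydroxyl.

Step 8
Reactants: 11 tert-butyl{[(3R)-hex-1-en-5-yn-3-yl]oxy}dimethylsilane
Product: 14 (3E,6R)-6-[(tert-butyldimethylsilyl)oxy]-4-methylocta-3,7-dien-1-ol, via alkenyldimethylalane 12 (not isolated), via lithium alkenylalanate 13 (not isolated)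
Conditions: AlMe3 (2.5 equiv), Cp2ZrCl2 (0.25 equiv), CH2Cl2, 0 °C → rt; evaporate excess AlMe3; n-BuLi (1 equiv), hexane/THF, −78 °C; ethylene oxide, −78 → 0 °C
Reagents that add atoms: trimethylaluminium, C[Al](C)C; ethylene oxide, C1CO1
Why: Negishi zirconium-catalysed syn-carboalumination of the terminal alkyne (methyl to the internal carbon, aluminium to the terminal carbon, the vinyl group being much slower) followed by opening of ethylene oxide by the alanate with retention gives only the E trisubstituted alkene (C1=C10).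

Step 9
Reactants: 14 (3E,6R)-6-[(tert-butyldimethylsilyl)oxy]-4-methylocta-3,7-dien-1-ol
Product: 15 (3E,6R)-6-[(tert-butyldimethylsilyl)oxy]-4-methylocta-3,7-dienal
Conditions: Dess–Martin periodinane, NaHCO3, CH2Cl2, 0 °C → rt; used crude at once
Reagents that add atoms: none
Why: Buffered Dess–Martin oxidation gives the β,γ-unsaturated aldehyde without base, so the E alkene does not move into conjugation.

Step 10
Reactants: 15 (3E,6R)-6-[(tert-butyldimethylsilyl)oxy]-4-methylocta-3,7-dienal; 7 1-({[(2Z)-3-iodobut-2-en-1-yl]oxy}methyl)-4-methoxybenzene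
Product: 16 (2Z,4S,6E,9R)-9-[(tert-butyldimethylsilyl)oxy]-1-[(4-methoxybenzyl)oxy]-3,7-dimethylundeca-2,6,10-trien-4-ol
Conditions: CrCl2 (4 equiv), NiCl2 (2 mol%), Kishi oxazoline–sulfonamide ligand (4.4 equiv, recovered), Et3N, THF, rt
Reagents that add atoms: none
Why: Nickel-catalysed, chromium-mediated Nozaki–Hiyama–Kishi alkenylation (divalent chromium, alkenyl on trivalent chromium) adds the vinyl iodide to the aldehyde with retention of the Z geometry, and the chiral sulfonamide ligand on chromium selects the aldehyde face to give the 4S carbinol (C3).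

Step 11
Reactants: 16 (2Z,4S,6E,9R)-9-[(tert-butyldimethylsilyl)oxy]-1-[(4-methoxybenzyl)oxy]-3,7-dimethylundeca-2,6,10-trien-4-ol
Product: 17 (2Z,4S,6E,9R)-9-[(tert-butyldimethylsilyl)oxy]-1-[(4-methoxybenzyl)oxy]-3,7-dimethylundeca-2,6,10-trien-4-yl 3-methylbutanoate
Conditions: 3-methylbutanoyl chloride, pyridine, DMAP (cat.), CH2Cl2, 0 °C → rt
Reagents that add atoms: 3-methylbutanoyl chloride, CC(C)CC(=O)Cl
Why: DMAP-catalysed O-acylation installs the final C3 isovalerate with retention and blocks later lactol or furan formation from the Z-γ-oxy enal.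

Step 12
Reactants: 17 (2Z,4S,6E,9R)-9-[(tert-butyldimethylsilyl)oxy]-1-[(4-methoxybenzyl)oxy]-3,7-dimethylundeca-2,6,10-trien-4-yl 3-methylbutanoate
Product: 18 (2Z,4S,6E,9R)-9-hydroxy-1-[(4-methoxybenzyl)oxy]-3,7-dimethylundeca-2,6,10-trien-4-yl 3-methylbutanoate
Conditions: HF·pyridine, pyridine, THF, 0 °C → rt
Reagents that add atoms: none
Why: Fluoride cleavage of the secondary silyl ether (Si–F bond formation) frees the C8 hydroxyl while the isovalerate, PMB ether and alkenes are inert.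

Step 13
Reactants: 18 (2Z,4S,6E,9R)-9-hydroxy-1-[(4-methoxybenzyl)oxy]-3,7-dimethylundeca-2,6,10-trien-4-yl 3-methylbutanoate; 3 (2R,3S)-2,3-dimethyloxirane-2-carboxylic acid
Product: 20 (2Z,4S,6E,9R)-1-[(4-methoxybenzyl)oxy]-3,7-dimethyl-4-[(3-methylbutanoyl)oxy]undeca-2,6,10-trien-9-yl (2R,3S)-2,3-dimethyloxirane-2-carboxylate, via mixed anhydride 19 (not isolated)
Conditions: 3, 2,4,6-trichlorobenzoyl chloride, Et3N, THF, rt; then 18, DMAP, toluene, rt
Reagents that add atoms: none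
Why: Yamaguchi esterification activates the hindered α,α-disubstituted epoxy acid as its mixed anhydride and DMAP transfers the acyl group to the secondary allylic alcohol with no stereocentre touched.

Step 14
Reactants: 20 (2Z,4S,6E,9R)-1-[(4-methoxybenzyl)oxy]-3,7-dimethyl-4-[(3-methylbutanoyl)oxy]undeca-2,6,10-trien-9-yl (2R,3S)-2,3-dimethyloxirane-2-carboxylate
Product: 21 (2Z,4S,6R,7R,9R)-6,7-epoxy-1-[(4-methoxybenzyl)oxy]-3,7-dimethyl-4-[(3-methylbutanoyl)oxy]undeca-2,10-dien-9-yl (2R,3S)-2,3-dimethyloxirane-2-carboxylate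
Conditions: D-fructose-derived Shi ketone (1,2:4,5-di-O-isopropylidene-β-D-erythro-2,3-hexodiulo-2,6-pyranose, 0.3 equiv), KHSO5 (as 2KHSO5·KHSO4·K2SO4), K2CO3, Bu4NHSO4, MeCN/dimethoxymethane, aqueous Na2B4O7 buffer, 0 °C
Reagents that add atoms: potassium peroxymonosulfate, [K+].[O-]S(=O)(=O)OO
Why: Shi asymmetric epoxidation (chiral dioxirane, spiro transition state) attacks only the electron-rich E-trisubstituted C1=C10 alkene (the Z alkene carries two allylic oxygens and the vinyl group is monosubstituted) and the D-fructose ketone gives the R,R oxirane (C1 R, C10 R).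

Step 15
Reactants: 21 (2Z,4S,6R,7R,9R)-6,7-epoxy-1-[(4-methoxybenzyl)oxy]-3,7-dimethyl-4-[(3-methylbutanoyl)oxy]undeca-2,10-dien-9-yl (2R,3S)-2,3-dimethyloxirane-2-carboxylate
Product: 22 (2Z,4S,6R,7R,9R)-6,7-epoxy-1-hydroxy-3,7-dimethyl-4-[(3-methylbutanoyl)oxy]undeca-2,10-dien-9-yl (2R,3S)-2,3-dimethyloxirane-2-carboxylate
Conditions: DDQ (1.3 equiv), CH2Cl2/pH 7 phosphate buffer, 0 °C
Reagents that add atoms: none
Why: Oxidative PMB cleavage by DDQ (hydride abstraction, then hydrolysis of the oxocarbenium ion) at neutral pH leaves both oxiranes, both esters and the alkenes intact.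

Step 16
Reactants: 22 (2Z,4S,6R,7R,9R)-6,7-epoxy-1-hydroxy-3,7-dimethyl-4-[(3-methylbutanoyl)oxy]undeca-2,10-dien-9-yl (2R,3S)-2,3-dimethyloxirane-2-carboxylate
Product: 23 (2Z,4S,6R,7R,9R)-6,7-epoxy-3,7-dimethyl-4-[(3-methylbutanoyl)oxy]-1-oxoundeca-2,10-dien-9-yl (2R,3S)-2,3-dimethyloxirane-2-carboxylate
Conditions: activated MnO2 (20 equiv), CH2Cl2, rt
Reagents that add atoms: none
Why: Chemoselective MnO2 oxidation of the primary allylic alcohol gives the enal with the Z geometry kept (as in nerol to neral).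

Step 17
Reactants: 23 (2Z,4S,6R,7R,9R)-6,7-epoxy-3,7-dimethyl-4-[(3-methylbutanoyl)oxy]-1-oxoundeca-2,10-dien-9-yl (2R,3S)-2,3-dimethyloxirane-2-carboxylate; 24 methyl 2-(bromomethyl)prop-2-enoate
Product: 25 methyl (2Z,4R,6R,7R,9S,10Z)-2-(bromomethyl)-4-{[(2R,3S)-2,3-dimethyloxirane-2-carbonyl]oxy}-6,7-epoxy-6,10-dimethyl-9-[(3-methylbutanoyl)oxy]-12-oxododeca-2,10-dienoate
Conditions: 24 (5 equiv), second-generation Hoveyda–Grubbs catalyst RuCl2(=CH-C6H4-2-OiPr)(H2IMes) (10 mol%), toluene, 60 °C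
Reagents that add atoms: none
Why: Olefin cross-metathesis joins the only terminal alkene of 23 to the 1,1-disubstituted acrylate (which cannot homodimerise), the conjugated trisubstituted enal alkene being inert, and gives the thermodynamic trisubstituted enoate (ester trans to C8, CH2Br cis to C8) with loss of ethene.

Step 18
Reactants: 25 methyl (2Z,4R,6R,7R,9S,10Z)-2-(bromomethyl)-4-{[(2R,3S)-2,3-dimethyloxirane-2-carbonyl]oxy}-6,7-epoxy-6,10-dimethyl-9-[(3-methylbutanoyl)oxy]-12-oxododeca-2,10-dienoate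
Product: 27 CNP0167461.4, via ring-closed hydroxy ester 26 (not isolated)
Conditions: CrCl2 (10 equiv), THF/DMF (20:1), 2 mM, 25 added over 8 h, 25 °C; then aqueous NH4Cl
Reagents that add atoms: none
Why: Intramolecular Nozaki–Hiyama (chromium Barbier) allylation–lactonisation, in which divalent chromium turns the allylic bromide into a 2-(methoxycarbonyl)allylchromium that attacks the Z-enal through C7 in a chair-like ten-membered transition state (C6/C7 anti, as known for chromium closures of germacranolide rings; attack anti to the C8–C9 ring bond with H8 eclipsing the allyl unit, which places C11 and the C8 ester as in the target), and the C6 alkoxide then closes the trans α-methylene-γ-lactone on the methyl ester, so C6 (R) and C7 (R) are set from C8 while both rings form in one operation.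

## Compound list

1 | (E)-2-methylbut-2-en-1-ol | C/C=C(\C)CO | starting material
2 | [(2S,3S)-2,3-dimethyloxiran-2-yl]methanol | OC[C@]1(C)O[C@H]1C | intermediate
3 | (2R,3S)-2,3-dimethyloxirane-2-carboxylic acid | OC(=O)[C@]1(C)O[C@H]1C | intermediate
4 | but-2-yn-1-ol | CC#CCO | starting material
5 | sodium 2,2-bis(2-methoxyethoxy)-3-methyl-2,5-dihydro-1,2-oxaaluminol-2-uide (cyclic vinylalanate) | CC1=CCO[Al-]1(OCCOC)OCCOC.[Na+] | intermediate
6 | (2Z)-3-iodobut-2-en-1-ol | OC/C=C(/C)I | intermediate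
7 | 1-({[(2Z)-3-iodobut-2-en-1-yl]oxy}methyl)-4-methoxybenzene | COc1ccc(COC/C=C(/C)I)cc1 | intermediate
8 | rac-2-vinyloxirane | C=CC1CO1 | starting material
9 | (2S)-2-vinyloxirane | C=C[C@H]1CO1 | intermediate
10 | (3R)-hex-1-en-5-yn-3-ol | C=C[C@H](O)CC#C | intermediate
11 | tert-butyl{[(3R)-hex-1-en-5-yn-3-yl]oxy}dimethylsilane | C=C[C@H](O[Si](C)(C)C(C)(C)C)CC#C | intermediate
12 | {(1E,4R)-4-[(tert-butyldimethylsilyl)oxy]-2-methylhexa-1,5-dien-1-yl}dimethylalumane | C[Al](C)/C=C(\C)C[C@@H](O[Si](C)(C)C(C)(C)C)C=C | intermediate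
13 | lithium butyl{(1E,4R)-4-[(tert-butyldimethylsilyl)oxy]-2-methylhexa-1,5-dien-1-yl}dimethylaluminate | [Li+].CCCC[Al-](C)(C)/C=C(\C)C[C@@H](O[Si](C)(C)C(C)(C)C)C=C | intermediate
14 | (3E,6R)-6-[(tert-butyldimethylsilyl)oxy]-4-methylocta-3,7-dien-1-ol | OCC/C=C(\C)C[C@@H](O[Si](C)(C)C(C)(C)C)C=C | intermediate
15 | (3E,6R)-6-[(tert-butyldimethylsilyl)oxy]-4-methylocta-3,7-dienal | O=CC/C=C(\C)C[C@@H](O[Si](C)(C)C(C)(C)C)C=C | intermediate
16 | (2Z,4S,6E,9R)-9-[(tert-butyldimethylsilyl)oxy]-1-[(4-methoxybenzyl)oxy]-3,7-dimethylundeca-2,6,10-trien-4-ol | COc1ccc(COC/C=C(/C)[C@@H](O)C/C=C(\C)C[C@@H](O[Si](C)(C)C(C)(C)C)C=C)cc1 | intermediate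
17 | (2Z,4S,6E,9R)-9-[(tert-butyldimethylsilyl)oxy]-1-[(4-methoxybenzyl)oxy]-3,7-dimethylundeca-2,6,10-trien-4-yl 3-methylbutanoate | COc1ccc(COC/C=C(/C)[C@@H](OC(=O)CC(C)C)C/C=C(\C)C[C@@H](O[Si](C)(C)C(C)(C)C)C=C)cc1 | intermediate
18 | (2Z,4S,6E,9R)-9-hydroxy-1-[(4-methoxybenzyl)oxy]-3,7-dimethylundeca-2,6,10-trien-4-yl 3-methylbutanoate | COc1ccc(COC/C=C(/C)[C@@H](OC(=O)CC(C)C)C/C=C(\C)C[C@@H](O)C=C)cc1 | intermediate
19 | (2R,3S)-2,3-dimethyloxirane-2-carboxylic 2,4,6-trichlorobenzoic anhydride | O=C(OC(=O)c1c(Cl)cc(Cl)cc1Cl)[C@]1(C)O[C@H]1C | intermediate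
20 | (2Z,4S,6E,9R)-1-[(4-methoxybenzyl)oxy]-3,7-dimethyl-4-[(3-methylbutanoyl)oxy]undeca-2,6,10-trien-9-yl (2R,3S)-2,3-dimethyloxirane-2-carboxylate | COc1ccc(COC/C=C(/C)[C@@H](OC(=O)CC(C)C)C/C=C(\C)C[C@@H](OC(=O)[C@]2(C)O[C@H]2C)C=C)cc1 | intermediate
21 | (2Z,4S,6R,7R,9R)-6,7-epoxy-1-[(4-methoxybenzyl)oxy]-3,7-dimethyl-4-[(3-methylbutanoyl)oxy]undeca-2,10-dien-9-yl (2R,3S)-2,3-dimethyloxirane-2-carboxylate | COc1ccc(COC/C=C(/C)[C@@H](OC(=O)CC(C)C)C[C@H]2O[C@]2(C)C[C@@H](OC(=O)[C@]3(C)O[C@H]3C)C=C)cc1 | intermediate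
22 | (2Z,4S,6R,7R,9R)-6,7-epoxy-1-hydroxy-3,7-dimethyl-4-[(3-methylbutanoyl)oxy]undeca-2,10-dien-9-yl (2R,3S)-2,3-dimethyloxirane-2-carboxylate | OC/C=C(/C)[C@@H](OC(=O)CC(C)C)C[C@H]1O[C@]1(C)C[C@@H](OC(=O)[C@]2(C)O[C@H]2C)C=C | intermediate
23 | (2Z,4S,6R,7R,9R)-6,7-epoxy-3,7-dimethyl-4-[(3-methylbutanoyl)oxy]-1-oxoundeca-2,10-dien-9-yl (2R,3S)-2,3-dimethyloxirane-2-carboxylate | O=C/C=C(/C)[C@@H](OC(=O)CC(C)C)C[C@H]1O[C@]1(C)C[C@@H](OC(=O)[C@]2(C)O[C@H]2C)C=C | intermediate
24 | methyl 2-(bromomethyl)prop-2-enoate | C=C(CBr)C(=O)OC | starting material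
25 | methyl (2Z,4R,6R,7R,9S,10Z)-2-(bromomethyl)-4-{[(2R,3S)-2,3-dimethyloxirane-2-carbonyl]oxy}-6,7-epoxy-6,10-dimethyl-9-[(3-methylbutanoyl)oxy]-12-oxododeca-2,10-dienoate | O=C/C=C(/C)[C@@H](OC(=O)CC(C)C)C[C@H]1O[C@]1(C)C[C@@H](OC(=O)[C@]2(C)O[C@H]2C)/C=C(\CBr)C(=O)OC | intermediate
26 | ring-closed hydroxy ester: open-lactone form of 27 with the ten-membered ring closed, free C6–OH and C12 methyl ester, same configurations as 27 (chromium alkoxide in the flask) | O[C@@H]1/C=C(/C)[C@@H](OC(=O)CC(C)C)C[C@H]2O[C@]2(C)C[C@@H](OC(=O)[C@]2(C)O[C@H]2C)[C@H]1C(=C)C(=O)OC | intermediate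
27 | CNP0167461.4: (1R,3S,4Z,6R,7R,8R,10R)-1,10-epoxy-3-(3-methylbutanoyloxy)-8-{[(2R,3S)-2,3-dimethyloxirane-2-carbonyl]oxy}germacra-4,11(13)-dien-12,6-olide | C=C1C(=O)O[C@@H]2/C=C(/C)[C@@H](OC(=O)CC(C)C)C[C@H]3O[C@]3(C)C[C@@H](OC(=O)[C@]3(C)O[C@H]3C)[C@@H]12 | target

## Step count and risks

Total steps: 18 (steps 1–2 make the acid 3, steps 3–4 the iodide 7, steps 5–18 the main chain). Longest linear sequence: 14 steps (8 → 27, steps 5–18).

Steps most likely to fail:

- **Step 18 (ring closure and lactonisation).** The allylchromium carries a carboxylate on the adjacent carbon (C8) and may lose it by 1,4-elimination; the C6/C7 facial selectivity is predicted, not proven. The fallback carries C8 as its silyl ether through the closure and esterifies last. It sets out from 17 and returns at 27. Shi epoxidation of 17 (as in step 14) gives the epoxy silyl ether F1. DDQ gives the allylic alcohol F2 and MnO2 the Z-enal F3. Cross-metathesis with 24 gives the silyl-protected bromo enal F4. CrCl2 closure gives the 8-O-silyl lactone F5 and HF·pyridine the 8-hydroxy lactone F6. Yamaguchi esterification of F6 with 3 gives 27.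

- **Step 17 (cross-metathesis).** Both partners are sluggish: a hindered secondary allylic ester and a 1,1-disubstituted acrylate. The fallback builds the same allylic bromide by carbonyl chemistry. It sets out from 23 and returns at 25. OsO4 (cat.)/NaIO4/2,6-lutidine cleaves the vinyl group (the enal C=C is electron-poor and is left) to the α-acyloxy dialdehyde F7. [1-(Methoxycarbonyl)vinyl]diisobutylaluminium (from methyl propiolate, i-Bu2AlH and N-methylmorpholine N-oxide) adds at −78 °C to the more electrophilic saturated aldehyde to give the Baylis–Hillman-type alcohol F8 (C3 epimers of the dodecenoate, which do not matter). N-Bromosuccinimide/Me2S converts F8 with allylic transposition into 25.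

- **Step 10 (asymmetric alkenylation).** Ligand control may be insufficient with the enolisable β,γ-unsaturated aldehyde. The fallback sets C3 by reagent-controlled ketone reduction. It sets out from 15 and 7 and returns at 16. Ligand-free CrCl2/NiCl2 coupling gives 16 mixed with its 4R epimer F9. Dess–Martin oxidation of the mixture gives the Z-enone F10. Reduction with catecholborane and (R)-2-methyl-CBS-oxazaborolidine at −78 °C (alkenyl as the large group) gives 16.

## Further compounds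

F1 | step 18 | (2Z,4S,6R,7R,9R)-9-[(tert-butyldimethylsilyl)oxy]-6,7-epoxy-1-[(4-methoxybenzyl)oxy]-3,7-dimethylundeca-2,10-dien-4-yl 3-methylbutanoate | COc1ccc(COC/C=C(/C)[C@@H](OC(=O)CC(C)C)C[C@H]2O[C@]2(C)C[C@@H](O[Si](C)(C)C(C)(C)C)C=C)cc1
F2 | step 18 | (2Z,4S,6R,7R,9R)-9-[(tert-butyldimethylsilyl)oxy]-6,7-epoxy-1-hydroxy-3,7-dimethylundeca-2,10-dien-4-yl 3-methylbutanoate | OC/C=C(/C)[C@@H](OC(=O)CC(C)C)C[C@H]1O[C@]1(C)C[C@@H](O[Si](C)(C)C(C)(C)C)C=C
F3 | step 18 | (2Z,4S,6R,7R,9R)-9-[(tert-butyldimethylsilyl)oxy]-6,7-epoxy-3,7-dimethyl-1-oxoundeca-2,10-dien-4-yl 3-methylbutanoate | O=C/C=C(/C)[C@@H](OC(=O)CC(C)C)C[C@H]1O[C@]1(C)C[C@@H](O[Si](C)(C)C(C)(C)C)C=C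
F4 | step 18 | methyl (2Z,4R,6R,7R,9S,10Z)-2-(bromomethyl)-4-[(tert-butyldimethylsilyl)oxy]-6,7-epoxy-6,10-dimethyl-9-[(3-methylbutanoyl)oxy]-12-oxododeca-2,10-dienoate | O=C/C=C(/C)[C@@H](OC(=O)CC(C)C)C[C@H]1O[C@]1(C)C[C@@H](O[Si](C)(C)C(C)(C)C)/C=C(\CBr)C(=O)OC
F5 | step 18 | (1R,3S,4Z,6R,7S,8R,10R)-8-[(tert-butyldimethylsilyl)oxy]-1,10-epoxy-3-(3-methylbutanoyloxy)germacra-4,11(13)-dien-12,6-olide | C=C1C(=O)O[C@@H]2/C=C(/C)[C@@H](OC(=O)CC(C)C)C[C@H]3O[C@]3(C)C[C@@H](O[Si](C)(C)C(C)(C)C)[C@@H]12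
F6 | step 18 | (1R,3S,4Z,6R,7R,8R,10R)-1,10-epoxy-8-hydroxy-3-(3-methylbutanoyloxy)germacra-4,11(13)-dien-12,6-olide | C=C1C(=O)O[C@@H]2/C=C(/C)[C@@H](OC(=O)CC(C)C)C[C@H]3O[C@]3(C)C[C@@H](O)[C@@H]12
F7 | step 17 | (2Z,4S,6R,7R,9R)-6,7-epoxy-3,7-dimethyl-4-[(3-methylbutanoyl)oxy]-1,10-dioxodec-2-en-9-yl (2R,3S)-2,3-dimethyloxirane-2-carboxylate | O=C/C=C(/C)[C@@H](OC(=O)CC(C)C)C[C@H]1O[C@]1(C)C[C@@H](OC(=O)[C@]2(C)O[C@H]2C)C=O
F8 | step 17 | methyl (4R,6R,7R,9S,10Z)-4-{[(2R,3S)-2,3-dimethyloxirane-2-carbonyl]oxy}-6,7-epoxy-3-hydroxy-6,10-dimethyl-2-methylidene-9-[(3-methylbutanoyl)oxy]-12-oxododec-10-enoate (C3 epimers) | O=C/C=C(/C)[C@@H](OC(=O)CC(C)C)C[C@H]1O[C@]1(C)C[C@@H](OC(=O)[C@]2(C)O[C@H]2C)C(O)C(=C)C(=O)OC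
F9 | step 10 | (2Z,4R,6E,9R)-9-[(tert-butyldimethylsilyl)oxy]-1-[(4-methoxybenzyl)oxy]-3,7-dimethylundeca-2,6,10-trien-4-ol | COc1ccc(COC/C=C(/C)[C@H](O)C/C=C(\C)C[C@@H](O[Si](C)(C)C(C)(C)C)C=C)cc1
F10 | step 10 | (2Z,6E,9R)-9-[(tert-butyldimethylsilyl)oxy]-1-[(4-methoxybenzyl)oxy]-3,7-dimethylundeca-2,6,10-trien-4-one | COc1ccc(COC/C=C(/C)C(=O)C/C=C(\C)C[C@@H](O[Si](C)(C)C(C)(C)C)C=C)cc1
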